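**Plan**

1. Retrosynthetic cuts: both phenols come from MOM ethers. The diaryl ketone is cut at the bond between the carbonyl carbon and C1' of ring A (aryllithium plus aldehyde, then oxidation). The formyl carbon is cut from C6 of ring B (ortho-formylation). Ring B is then dearomatized on paper: C4a regains a hydroxyl, the pyran bond O1–C8a is cut, and C4a–C4 is cut to an acetylide and p-benzoquinone monoketal. In ring A the C2'–CH2 (prenyl) bond is cut (directed ortho-metalation).
2. Enabling feature: in ring B the C7 hydroxyl, the ether carbon C8a and the chain-bearing C4a stand 1,3,4. Ring B is therefore the dehydration product of a 4-hydroxy-4-alkenylcyclohexa-2,5-dienone in which C7 is the carbonyl carbon, C4a the carbinol carbon and C8a a β-carbon. The (Z)-C3=C4 alkene holds the tertiary O1 directly over C8a.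
3. Forward, ring B and pyran: acetylide addition to the quinone monoketal makes C4a–C4, Lindlar reduction sets (Z)-C3=C4, and the ketal is hydrolysed. O1 then adds to C8a (pyran ring) and loss of the C4a hydroxyl as water aromatizes ring B. Ring B is thus carried as a cyclohexadienone through steps 1 to 4; the extra C4a hydroxyl is the only helper and leaves in the ring-closing step.
4. Forward, remainder: C6 is formylated and the phenol masked. Ring A (two steps from 3-bromophenol) is joined as its aryllithium, the carbinol is oxidized, and both MOM groups are removed.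
5. Stereochemistry: the target is achiral. The only element to control is the (Z) alkene needed for closure (syn semi-hydrogenation, afterwards locked in the ring). The stereocentres of the bicyclic ketone of the key step and of the diaryl carbinol are racemic and are erased.

Key step: step 4

Remark: chromene numbering (O1, C2, C3, C4, C4a, C5 to C8, C8a) is used for the pyran ring and ring B, primed numbers (C1' to C6') for ring A.
Assumption: 4,4-dimethoxycyclohexa-2,5-dien-1-one is taken as a purchased material (otherwise one oxidation step from 4-methoxyphenol).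

**Route**

Step 1
Reactants: 1 4,4-dimethoxycyclohexa-2,5-dien-1-one; 2 2-methylbut-3-yn-2-ol
Product: 4 1-(3-hydroxy-3-methylbut-1-yn-1-yl)-4,4-dimethoxycyclohexa-2,5-dien-1-ol, via dilithio alkynolate 3 (not isolated)
Conditions: 2, n-BuLi (2.1 equiv), THF, −78 to 0 °C; then 1, −78 to 0 °C; aqueous work-up
Reagents that add atoms: none
Why: 1,2-Addition of a lithium acetylide to the only free carbonyl of the quinone monoketal forms the C4a–C4 bond while the ketal masks the future C7 oxygen; the new carbinol carbon lies on the mirror plane of the ring and is not a stereocentre.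

Step 2
Reactants: 4 1-(3-hydroxy-3-methylbut-1-yn-1-yl)-4,4-dimethoxycyclohexa-2,5-dien-1-ol
Product: 5 1-[(1Z)-3-hydroxy-3-methylbut-1-en-1-yl]-4,4-dimethoxycyclohexa-2,5-dien-1-ol
Conditions: H2 (1 atm), Pd on CaCO3 poisoned with Pb(OAc)2 (Lindlar catalyst), quinoline, EtOAc, rt
Reagents that add atoms: none
Why: Lindlar semi-hydrogenation adds H2 syn to the alkyne and so fixes the (Z)-C3=C4 geometry, while the two ring alkenes, each flanked by quaternary carbons, should be reduced far more slowly on the poisoned catalyst.

Step 3
Reactants: 5 1-[(1Z)-3-hydroxy-3-methylbut-1-en-1-yl]-4,4-dimethoxycyclohexa-2,5-dien-1-ol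
Product: 6 4-hydroxy-4-[(1Z)-3-hydroxy-3-methylbut-1-en-1-yl]cyclohexa-2,5-dien-1-one
Conditions: oxalic acid (5% aq.), THF, 0 °C to rt; NaHCO3 quench; crude product used at once
Reagents that add atoms: water, O
Why: Acetal hydrolysis of a quinone monoketal needs only very mild aqueous acid, far milder than ionization of the tertiary allylic alcohols requires, and unveils the cross-conjugated dienone (C7=O) without creating a stereocentre.

Step 4
Reactants: 6 4-hydroxy-4-[(1Z)-3-hydroxy-3-methylbut-1-en-1-yl]cyclohexa-2,5-dien-1-one
Product: 8 2,2-dimethyl-2H-chromen-7-ol, via bicyclic hydroxy enone 7 (not isolated)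
Conditions: KOtBu (0.1 equiv), THF, 0 °C; then camphorsulfonic acid (0.3 equiv), CH2Cl2/THF, 0 °C to rt
Reagents that add atoms: none
Why: Catalytic tert-butoxide generates the tertiary C2 alkoxide, whose O1 is held by the (Z)-C3=C4 alkene over the β-carbon C8a of the dienone and should add there in a 6-exo-trig oxa-Michael closure that forms the O1–C8a bond and the pyran ring of 7; acid then protonates the C4a hydroxyl, which leaves as water through the dienol and cyclohexadienyl cation (the dehydration of an arene hydrate), and loss of the C8a proton with enolization of C7=O gives the phenol 8. The closest known reaction types are the oxa-Michael cyclization of 4-(hydroxyalkyl)-4-hydroxycyclohexadienones to cis-fused bicyclic ethers and the Michael addition–dehydrative aromatization of p-quinols to meta-substituted phenols. The tether allows only cis fusion at C4a/C8a of 7 (racemic), and both centres are erased on aromatization. The two β-carbons C5 and C8a are enantiotopic, so either attack leads to the same chromenol, and only O1, not the C4a hydroxyl, can reach a β-carbon. The selectivity that matters is conjugate addition before any acid is present: once O1 is bound as the ring ether, ionization at C2 with capture by the C4a hydroxyl (spiro ether) and the dienone–phenol shift of the free quinol should be suppressed. The pattern of ring B (O1 meta and C4a para to the C7 hydroxyl) follows from the dienone itself and needs no leaving group or metal at C8a.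

Step 5
Reactants: 8 2,2-dimethyl-2H-chromen-7-ol
Product: 9 7-hydroxy-2,2-dimethyl-2H-chromene-6-carbaldehyde
Conditions: MgCl2 (1.5 equiv), Et3N (3.75 equiv), paraformaldehyde (excess), MeCN, reflux; dilute HCl work-up
Reagents that add atoms: paraformaldehyde (as formaldehyde), C=O
Why: Ortho-specific formylation of the magnesium phenoxide with formaldehyde (Casnati–Skattebøl reaction) should go to C6, the unhindered ortho carbon, and not to C8, which is flanked by O1, as is usual for 3-alkoxyphenols; the basic medium leaves the chromene alkene untouched.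

Step 6
Reactants: 9 7-hydroxy-2,2-dimethyl-2H-chromene-6-carbaldehyde
Product: 10 7-(methoxymethoxy)-2,2-dimethyl-2H-chromene-6-carbaldehyde
Conditions: MOMCl, i-Pr2NEt, CH2Cl2, 0 °C to reflux
Reagents that add atoms: chloromethyl methyl ether (MOMCl), COCCl
Why: O-Alkylation of the phenol with MOMCl (Williamson-type ether formation) masks the acidic chelated hydroxyl before the aryllithium addition and tolerates the aldehyde and the chromene.

Step 7
Reactants: 11 3-bromophenol
Product: 12 1-bromo-3-(methoxymethoxy)benzene
Conditions: MOMCl, i-Pr2NEt, CH2Cl2, 0 °C to rt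
Reagents that add atoms: chloromethyl methyl ether (MOMCl), COCCl
Why: O-Alkylation of the phenol with MOMCl (Williamson-type ether formation) installs an ether that serves both as protecting group and as ortho-directing group for step 8.

Step 8
Reactants: 12 1-bromo-3-(methoxymethoxy)benzene; 13 1-bromo-3-methylbut-2-ene
Product: 16 1-bromo-3-(methoxymethoxy)-2-(3-methylbut-2-en-1-yl)benzene, via aryllithium 14 (not isolated), via arylcopper 15 (not isolated)
Conditions: LiN(i-Pr)2 (LDA, 1.1 equiv), THF, −78 °C; CuBr·SMe2 (1.1 equiv), −78 °C; then 13, −78 to 0 °C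
Reagents that add atoms: none
Why: Directed ortho-metalation removes the proton at C2', the most acidic site because it lies between the coordinating OMOM group and the bromine (an amide base does not exchange the bromine), and the derived arylcopper should be allylated by prenyl bromide at its primary carbon (SN2), which sets the contiguous 1',2',3' pattern of ring A without a stereocentre.

Step 9
Reactants: 16 1-bromo-3-(methoxymethoxy)-2-(3-methylbut-2-en-1-yl)benzene; 10 7-(methoxymethoxy)-2,2-dimethyl-2H-chromene-6-carbaldehyde
Product: 18 [3-(methoxymethoxy)-2-(3-methylbut-2-en-1-yl)phenyl][7-(methoxymethoxy)-2,2-dimethyl-2H-chromen-6-yl]methanol, via aryllithium 17 (not isolated)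
Conditions: 16, n-BuLi (1.05 equiv), THF, −78 °C; then 10, −78 to −20 °C; aqueous work-up
Reagents that add atoms: none
Why: Bromine–lithium exchange followed by 1,2-addition of the aryllithium to the non-enolizable aldehyde forms the bond from C1' to the carbinol carbon; the new carbinol stereocentre is formed as a racemate and is removed by the oxidation in step 10.

Step 10
Reactants: 18 [3-(methoxymethoxy)-2-(3-methylbut-2-en-1-yl)phenyl][7-(methoxymethoxy)-2,2-dimethyl-2H-chromen-6-yl]methanol
Product: 19 [3-(methoxymethoxy)-2-(3-methylbut-2-en-1-yl)phenyl][7-(methoxymethoxy)-2,2-dimethyl-2H-chromen-6-yl]methanone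
Conditions: Dess–Martin periodinane (1.3 equiv), NaHCO3, CH2Cl2, 0 °C to rt
Reagents that add atoms: none
Why: Dess–Martin oxidation converts the doubly benzylic secondary alcohol into the diaryl ketone under buffered conditions that spare the prenyl and chromene alkenes and the MOM ethers, and it removes the only stereocentre.

Step 11
Reactants: 19 [3-(methoxymethoxy)-2-(3-methylbut-2-en-1-yl)phenyl][7-(methoxymethoxy)-2,2-dimethyl-2H-chromen-6-yl]methanone
Product: 20 cudraphenone A
Conditions: HCl (3 M aq.), MeOH, rt to 40 °C
Reagents that add atoms: none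
Why: Acid-catalysed acetal cleavage (MOM removal) in methanol frees both phenols, the one ortho to the carbonyl fastest, under conditions of a kind that prenylated phenols and 2,2-dimethylchromenes normally survive.

**Compound list**

1 | 4,4-dimethoxycyclohexa-2,5-dien-1-one | COC1(OC)C=CC(=O)C=C1 | starting material
2 | 2-methylbut-3-yn-2-ol | CC(C)(O)C#C | starting material
3 | lithium 4-lithio-2-methylbut-3-yn-2-olate (dilithio alkynolate, formed in the flask) | [Li]C#CC(C)(C)O[Li] | intermediate
4 | 1-(3-hydroxy-3-methylbut-1-yn-1-yl)-4,4-dimethoxycyclohexa-2,5-dien-1-ol | COC1(OC)C=CC(O)(C#CC(C)(C)O)C=C1 | intermediate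
5 | 1-[(1Z)-3-hydroxy-3-methylbut-1-en-1-yl]-4,4-dimethoxycyclohexa-2,5-dien-1-ol | COC1(OC)C=CC(O)(/C=C\C(C)(C)O)C=C1 | intermediate
6 | 4-hydroxy-4-[(1Z)-3-hydroxy-3-methylbut-1-en-1-yl]cyclohexa-2,5-dien-1-one | CC(C)(O)/C=C\C1(O)C=CC(=O)C=C1 | intermediate
7 | (4aS*,8aS*)-4a-hydroxy-2,2-dimethyl-4a,8a-dihydro-2H-chromen-7(8H)-one (bicyclic hydroxy enone, cis ring fusion, racemic, one enantiomer written, formed in the flask) | CC1(C)C=C[C@]2(O)C=CC(=O)C[C@@H]2O1 | intermediate
8 | 2,2-dimethyl-2H-chromen-7-ol | CC1(C)C=Cc2ccc(O)cc2O1 | intermediate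
9 | 7-hydroxy-2,2-dimethyl-2H-chromene-6-carbaldehyde | CC1(C)C=Cc2cc(C=O)c(O)cc2O1 | intermediate
10 | 7-(methoxymethoxy)-2,2-dimethyl-2H-chromene-6-carbaldehyde | COCOc1cc2OC(C)(C)C=Cc2cc1C=O | intermediate
11 | 3-bromophenol | Oc1cccc(Br)c1 | starting material
12 | 1-bromo-3-(methoxymethoxy)benzene | COCOc1cccc(Br)c1 | intermediate
13 | 1-bromo-3-methylbut-2-ene (prenyl bromide) | CC(C)=CCBr | starting material
14 | [2-bromo-6-(methoxymethoxy)phenyl]lithium (aryllithium, formed in the flask) | [Li]c1c(Br)cccc1OCOC | intermediate
15 | [2-bromo-6-(methoxymethoxy)phenyl]copper (arylcopper, formed in the flask) | [Cu]c1c(Br)cccc1OCOC | intermediate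
16 | 1-bromo-3-(methoxymethoxy)-2-(3-methylbut-2-en-1-yl)benzene | COCOc1cccc(Br)c1CC=C(C)C | intermediate
17 | [3-(methoxymethoxy)-2-(3-methylbut-2-en-1-yl)phenyl]lithium (aryllithium, formed in the flask) | [Li]c1cccc(OCOC)c1CC=C(C)C | intermediate
18 | [3-(methoxymethoxy)-2-(3-methylbut-2-en-1-yl)phenyl][7-(methoxymethoxy)-2,2-dimethyl-2H-chromen-6-yl]methanol (racemic) | COCOc1cccc(C(O)c2cc3C=CC(C)(C)Oc3cc2OCOC)c1CC=C(C)C | intermediate
19 | [3-(methoxymethoxy)-2-(3-methylbut-2-en-1-yl)phenyl][7-(methoxymethoxy)-2,2-dimethyl-2H-chromen-6-yl]methanone | COCOc1cccc(C(=O)c2cc3C=CC(C)(C)Oc3cc2OCOC)c1CC=C(C)C | intermediate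
20 | cudraphenone A, (7-hydroxy-2,2-dimethyl-2H-chromen-6-yl)[3-hydroxy-2-(3-methylbut-2-en-1-yl)phenyl]methanone | CC(C)=CCc1c(O)cccc1C(=O)c1cc2c(cc1O)OC(C)(C)C=C2 | target

**Step count and risks**

Total step count: 11. Longest linear sequence: 9 steps (steps 1 to 6, then 9 to 11); ring A is made in a 2-step branch (steps 7 and 8) that joins at step 9.

Steps most likely to fail:

1. Step 4. What may go wrong: ionization of the tertiary allylic C2 hydroxyl and capture by the C4a hydroxyl (closure of a five-membered spiro ether), migration of the alkenyl group in a dienone–phenol shift, reversal of the conjugate addition before dehydration, or acid-induced oligomerization of the electron-rich chromenol. Fallback: the pyran is closed at the same O1–C8a bond by nucleophilic aromatic substitution, with a formyl group para to C8a as activator. The fallback sets out from 2. Commercial 5-bromo-4-fluoro-2-hydroxybenzaldehyde would be protected (MOMCl, i-Pr2NEt) as 5-bromo-4-fluoro-2-(methoxymethoxy)benzaldehyde F1. Sonogashira coupling of F1 with 2 (PdCl2(PPh3)2, CuI, Et3N) should give 4-fluoro-5-(3-hydroxy-3-methylbut-1-yn-1-yl)-2-(methoxymethoxy)benzaldehyde F2. Lindlar semi-hydrogenation should give 4-fluoro-5-[(1Z)-3-hydroxy-3-methylbut-1-en-1-yl]-2-(methoxymethoxy)benzaldehyde F3. Cs2CO3 in DMF should then let the tertiary alkoxide displace the fluoride para to the aldehyde, which returns to the route at 10 (steps 1 to 6 are bypassed).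

2. Step 8. What may go wrong: loss of LiBr from the ortho-bromo aryllithium to an aryne, migration of the bromine along the ring, or allylation through the tertiary terminus of the prenyl unit. Fallback: the C2'–C bond is made by a sigmatropic shift instead of a metalation. The fallback sets out from 11. O-Allylation (allyl bromide, K2CO3, acetone) would give 1-bromo-3-(prop-2-en-1-yloxy)benzene F4. Aromatic Claisen rearrangement (N,N-diethylaniline, about 190 °C) to the carbon between the oxygen and the bromine should give 3-bromo-2-(prop-2-en-1-yl)phenol F5; migration to the other ortho carbon is the competing process, and the isomers would be separated. Protection (MOMCl, i-Pr2NEt) would give 1-bromo-3-(methoxymethoxy)-2-(prop-2-en-1-yl)benzene F6. Cross-metathesis with 2-methylbut-2-ene (second-generation Grubbs catalyst RuCl2(=CHPh)(PCy3)(H2IMes), CH2Cl2, 40 °C) should turn the allyl into the prenyl group and return to the route at 16.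

3. Step 11. What may go wrong: acid-promoted addition of methanol to the electron-rich chromene C3=C4 bond, or its oligomerization, while the less labile ring A MOM ether is being cleaved. Fallback: the only acid treatment is moved to a stage without a chromene, and the last unmasking is done with fluoride. The fallback sets out from 16 and 9. The MOM group of 16 would be removed at once (HCl, MeOH) to give 3-bromo-2-(3-methylbut-2-en-1-yl)phenol F7, which would be silylated (TBSCl, imidazole, DMF) to [3-bromo-2-(3-methylbut-2-en-1-yl)phenoxy](tert-butyl)dimethylsilane F8. Bromine–lithium exchange (n-BuLi, THF, −78 °C) should give {3-[tert-butyl(dimethyl)silyloxy]-2-(3-methylbut-2-en-1-yl)phenyl}lithium F9, which would be added to sodium 6-formyl-2,2-dimethyl-2H-chromen-7-olate F10 (from 9 and NaH, THF) to give {3-[tert-butyl(dimethyl)silyloxy]-2-(3-methylbut-2-en-1-yl)phenyl}(7-hydroxy-2,2-dimethyl-2H-chromen-6-yl)methanol F11. MnO2 (CH2Cl2, rt) should oxidize the benzylic carbinol to {3-[tert-butyl(dimethyl)silyloxy]-2-(3-methylbut-2-en-1-yl)phenyl}(7-hydroxy-2,2-dimethyl-2H-chromen-6-yl)methanone F12, and Bu4NF (THF, 0 °C) should remove the silyl group, which returns to the route at 20.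

**Further compounds**

F1 | step 4 | 5-bromo-4-fluoro-2-(methoxymethoxy)benzaldehyde | COCOc1cc(F)c(Br)cc1C=O
F2 | step 4 | 4-fluoro-5-(3-hydroxy-3-methylbut-1-yn-1-yl)-2-(methoxymethoxy)benzaldehyde | COCOc1cc(F)c(C#CC(C)(C)O)cc1C=O
F3 | step 4 | 4-fluoro-5-[(1Z)-3-hydroxy-3-methylbut-1-en-1-yl]-2-(methoxymethoxy)benzaldehyde | COCOc1cc(F)c(/C=C\C(C)(C)O)cc1C=O
F4 | step 8 | 1-bromo-3-(prop-2-en-1-yloxy)benzene | C=CCOc1cccc(Br)c1
F5 | step 8 | 3-bromo-2-(prop-2-en-1-yl)phenol | Oc1cccc(Br)c1CC=C
F6 | step 8 | 1-bromo-3-(methoxymethoxy)-2-(prop-2-en-1-yl)benzene | COCOc1cccc(Br)c1CC=C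
F7 | step 11 | 3-bromo-2-(3-methylbut-2-en-1-yl)phenol | CC(C)=CCc1c(O)cccc1Br
F8 | step 11 | [3-bromo-2-(3-methylbut-2-en-1-yl)phenoxy](tert-butyl)dimethylsilane | CC(C)=CCc1c(Br)cccc1O[Si](C)(C)C(C)(C)C
F9 | step 11 | {3-[tert-butyl(dimethyl)silyloxy]-2-(3-methylbut-2-en-1-yl)phenyl}lithium | [Li]c1cccc(O[Si](C)(C)C(C)(C)C)c1CC=C(C)C
F10 | step 11 | sodium 6-formyl-2,2-dimethyl-2H-chromen-7-olate | [Na+].[O-]c1cc2OC(C)(C)C=Cc2cc1C=O
F11 | step 11 | {3-[tert-butyl(dimethyl)silyloxy]-2-(3-methylbut-2-en-1-yl)phenyl}(7-hydroxy-2,2-dimethyl-2H-chromen-6-yl)methanol (racemic) | CC(C)=CCc1c(O[Si](C)(C)C(C)(C)C)cccc1C(O)c1cc2C=CC(C)(C)Oc2cc1O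
F12 | step 11 | {3-[tert-butyl(dimethyl)silyloxy]-2-(3-methylbut-2-en-1-yl)phenyl}(7-hydroxy-2,2-dimethyl-2H-chromen-6-yl)methanone | CC(C)=CCc1c(O[Si](C)(C)C(C)(C)C)cccc1C(=O)c1cc2C=CC(C)(C)Oc2cc1O
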